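**Plan** (numbering as in the name: C1 = quaternary carbinol carrying C7H2OBz, C2 = CHOH, C3 = CHOBz, C4 = CHOH, C5=C6; beta = the face of the C2 hydroxyl)
- Retrosynthesis: a) C1–O and C4–O, cis-1,4 across C5=C6, are cut together, as the O2 adduct of the diene C1=C6–C5=C4. b) C3–OBz is cut by a retro-SN2′ that ties the C2 oxygen back to C5 as an oxa bridge. c) The carbocycle is cut at C1–C2 and C5–C6.
- Enabling feature: in the cyclohexene ring the run C2–C3–C4–C5 starts at an oxygen-bearing carbon and ends at an sp2 carbon 1,4 to it. It is the carbon chain of furan, with the C2 oxygen as the furan oxygen, and C6–C1–C7 is the chain of an acrolein. One [4+2] event therefore builds the whole C7 skeleton from two flat achiral molecules.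
- Forward: the Diels-Alder reaction closes the carbocycle together with a temporary 7-oxa bridge. The helpers then leave in turn. CHO becomes C7H2O, Br leaves through a spiro-epoxide to give C1=C6, the bridge is opened by the benzoate needed at C3, and O2 moves the double bond to C5=C6.
- Stereochemistry: C2 comes from the chiral boron catalyst of the cycloaddition. C3 comes from attack anti to the bridge (trans to C2–OH). C1 and C4 come from suprafacial O2 addition on the face of C2–OH, opposite to C3–OBz.

Key step: step 2

Assumption: the sense of induction of the oxazaborolidinone and of the ferrocenyl diphosphine is taken from the closest analogues (cyclopentadiene with 2-bromoacrolein; benzo-fused oxabicycles). If either proves opposite, its equally available antipode is used.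

**Step 1**
Reactants: 1 acrolein
Product: 3 2-bromoacrolein, via 2,3-dibromopropanal 2 (not isolated)
Conditions: Br2, CH2Cl2, −78 to 0 °C; then Et3N, 0 °C
Reagents that add atoms: bromine, BrBr
Why: Electrophilic addition of bromine to the C=C bond gives the 2,3-dibromide, whose acidic alpha hydrogen lets Et3N expel the beta bromide (bromination-dehydrobromination, E1cB type), and no stereocentre remains.

**Step 2**
Reactants: 3 2-bromoacrolein; 4 furan
Product: 5 (1S,2S,4S)-2-bromo-7-oxabicyclo[2.2.1]hept-5-ene-2-carbaldehyde (CHO exo; Br endo)
Conditions: furan (5 equiv), B-butyl-oxazaborolidinone made from N-tosyl-(R)-tryptophan and n-BuB(OH)2 (10 mol %), CH2Cl2, −78 °C; cold aq NaHCO3 work-up, crude product used at once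
Reagents that add atoms: none
Why: The boron Lewis acid binds the formyl oxygen of 3 and lowers its LUMO, so that furan adds as the 4π partner in a concerted but asynchronous Diels-Alder reaction (C5–C6 leading, C2–C1 following) at a temperature at which cycloreversion of the labile adduct is frozen. The closest known reaction type is the oxazaborolidinone-catalysed enantioselective Diels-Alder reaction of 2-haloacroleins with cyclopentadiene and furan. The one event closes the six-membered carbocycle C1–C6 and, with it, the oxolane ring C2–C1–C6–C5–O of the temporary 7-oxanorbornene, both by intermolecular suprafacial-suprafacial [4+2] closure. C1 is fixed by the dienophile face left open by the indole ring that stacks over the bound bromoacrolein, and C2 and C5 are tied to that face by the exo-formyl (endo-bromine) transition state that alpha-halogen substitution favours. The step needs enantioface and exo selectivity together, because C1 is flattened in step 4 and an endo adduct from the same face would end as the antipode of 8; regioselectivity is no issue because furan is symmetric, and cycloaddition is kept ahead of Friedel-Crafts-type alkylation of furan by the low temperature and the mild Lewis acid. The two sigma bonds made are C1–C2 and C5–C6 of the target, and the helpers removed later are bromine (alkyne oxidation level, exo control), the formyl group (activation, later C7) and the oxa bridge (stores the C2 oxygen and a leaving group at C5).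

**Step 3**
Reactants: 5 (1S,2S,4S)-2-bromo-7-oxabicyclo[2.2.1]hept-5-ene-2-carbaldehyde
Product: 6 [(1S,2R,4S)-2-bromo-7-oxabicyclo[2.2.1]hept-5-en-2-yl]methanol
Conditions: NaBH4, MeOH–THF, −40 to 0 °C
Reagents that add atoms: none
Why: Borohydride 1,2-reduction of the aldehyde is far faster than any attack on the tertiary bromide or the strained alkene, removes the acceptor that drives cycloreversion, and leaves C1, C2 and C5 untouched.

**Step 4**
Reactants: 6 [(1S,2R,4S)-2-bromo-7-oxabicyclo[2.2.1]hept-5-en-2-yl]methanol
Product: 8 [(1S,4R)-7-oxabicyclo[2.2.1]hepta-2,5-dien-2-yl]methanol, via spiro-epoxide 7 (not isolated)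
Conditions: LiN(iPr)2 (3 equiv), THF, −78 °C to rt; then H2O
Reagents that add atoms: none
Why: The lithium alkoxide displaces the endo tertiary bromide from the rear (3-exo-tet closure) to give spiro-epoxide 7 with its oxygen exo, and a second equivalent of amide removes the exo hydrogen at C6 that is syn-coplanar with the lithium-bound C1–O bond (base-induced epoxide to allylic alcohol rearrangement), which takes out bromine, creates C1=C6 and leaves the bridgehead centres C2 and C5 intact.

**Step 5**
Reactants: 8 [(1S,4R)-7-oxabicyclo[2.2.1]hepta-2,5-dien-2-yl]methanol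
Product: 9 [(1S,4R)-7-oxabicyclo[2.2.1]hepta-2,5-dien-2-yl]methyl benzoate
Conditions: BzCl, pyridine, CH2Cl2, 0 °C
Reagents that add atoms: benzoyl chloride, O=C(Cl)c1ccccc1
Why: Acylation of a primary allylic alcohol under basic, acid-free conditions is tolerated by the acid-labile oxanorbornadiene and touches no stereocentre.

**Step 6**
Reactants: 9 [(1S,4R)-7-oxabicyclo[2.2.1]hepta-2,5-dien-2-yl]methyl benzoate
Product: 10 [(5R,6R)-5-(benzoyloxy)-6-hydroxycyclohexa-1,3-dien-1-yl]methyl benzoate
Conditions: [Rh(cod)Cl]2 (2.5 mol %), (R)-1-[(S)-2-(diphenylphosphino)ferrocenyl]ethyldi-tert-butylphosphine (6 mol %), PhCO2H, Et3N, THF, 50 °C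
Reagents that add atoms: benzoic acid, O=C(O)c1ccccc1
Why: Monovalent rhodium bound on the exo face to C3=C4 and the bridge oxygen inserts into the less hindered bridgehead bond C5–O, and benzoate attacks the allyl terminus C3 from the endo face (anti SN2′, the known rhodium-catalysed ring opening of oxabicyclic alkenes by carboxylates), so that C3–OBz is set trans to the retained C2–OH, while the matched ligand reinforces the choice of C5–O over C2–O and should divert the minor enantiomer of 9 into a separable constitutional isomer.

**Step 7**
Reactants: 10 [(5R,6R)-5-(benzoyloxy)-6-hydroxycyclohexa-1,3-dien-1-yl]methyl benzoate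
Product: 12 1alpha-benzoyloxymethyl-3alpha-benzoyloxycyclohex-5-en-1beta,2beta,4beta-triol (target), via endoperoxide 11 (not isolated)
Conditions: O2, tetraphenylporphyrin (cat.), visible light, CH2Cl2, −20 °C; then thiourea, MeOH, 0 °C to rt
Reagents that add atoms: dioxygen, O=O
Why: Singlet oxygen adds to the s-cis diene C1=C6–C5=C4 in a suprafacial [4+2] cycloaddition on the beta face, which is steered by hydrogen bonding to the allylic C2–OH and left open by the pseudoaxial alpha C3–OBz, so that C1–O and C4–O are set cis to each other and to C2–OH and the double bond lands at C5=C6, and thiourea then cleaves only the O–O bond (photooxygenation-thiourea route to cis-2-ene-1,4-diols).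

**Compound list**
1 | acrolein | C=CC=O | starting material
2 | 2,3-dibromopropanal (racemic) | O=CC(Br)CBr | intermediate
3 | 2-bromoacrolein | C=C(Br)C=O | intermediate
4 | furan | c1ccoc1 | starting material
5 | (1S,2S,4S)-2-bromo-7-oxabicyclo[2.2.1]hept-5-ene-2-carbaldehyde (CHO exo, Br endo) | O=C[C@]1(Br)C[C@H]2C=C[C@@H]1O2 | intermediate
6 | [(1S,2R,4S)-2-bromo-7-oxabicyclo[2.2.1]hept-5-en-2-yl]methanol (CH2OH exo, Br endo) | OC[C@]1(Br)C[C@H]2C=C[C@@H]1O2 | intermediate
7 | (1S,2S,4S)-spiro[7-oxabicyclo[2.2.1]hept-5-ene-2,2'-oxirane] (oxirane O exo, CH2 endo) | C1O[C@@]12C[C@H]3C=C[C@@H]2O3 | intermediate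
8 | [(1S,4R)-7-oxabicyclo[2.2.1]hepta-2,5-dien-2-yl]methanol | OCC1=C[C@H]2C=C[C@@H]1O2 | intermediate
9 | [(1S,4R)-7-oxabicyclo[2.2.1]hepta-2,5-dien-2-yl]methyl benzoate | O=C(OCC1=C[C@H]2C=C[C@@H]1O2)c1ccccc1 | intermediate
10 | [(5R,6R)-5-(benzoyloxy)-6-hydroxycyclohexa-1,3-dien-1-yl]methyl benzoate (trans; target numbering 2beta-OH, 3alpha-OBz) | O=C(OCC1=CC=C[C@@H](OC(=O)c2ccccc2)[C@@H]1O)c1ccccc1 | intermediate
11 | [8-(benzoyloxy)-7-hydroxy-2,3-dioxabicyclo[2.2.2]oct-5-en-1-yl]methyl benzoate, the 1beta,4beta-epidioxide of 10 (peroxide bridge syn to OH, anti to OBz) | O=C(OC[C@]12C=C[C@H](OO1)[C@@H](OC(=O)c3ccccc3)[C@@H]2O)c4ccccc4 | intermediate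
12 | [(1S,4S,5R,6S)-5-(benzoyloxy)-1,4,6-trihydroxycyclohex-2-en-1-yl]methyl benzoate = 1alpha-benzoyloxymethyl-3alpha-benzoyloxycyclohex-5-en-1beta,2beta,4beta-triol | O=C(OC[C@@]1(O)C=C[C@H](O)[C@@H](OC(=O)c2ccccc2)[C@@H]1O)c1ccccc1 | target

**Total step count:** 7. **Longest linear sequence:** 7 steps (1 to 12); furan enters as purchased.

**Steps most likely to fail**

*Step 6.* Three processes threaten it. The strained, acid-labile oxanorbornadiene may isomerise to a phenol. The dihydrodiol ester may lose benzoic acid under the warm buffered conditions, which is also an aromatisation. Rhodium may insert into the C2–O bond instead of the C5–O bond.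

The fallback sets out from 6 and comes back at 10. It opens the bridge before the second ring double bond exists, so that steps 4 and 5 are bypassed. Compound 6 is benzoylated (BzCl, pyridine) to [(1S,2R,4S)-2-bromo-7-oxabicyclo[2.2.1]hept-5-en-2-yl]methyl benzoate F1. Its C1 is sp3, so neither it nor its product can aromatise. Ring opening by benzoate follows under the iodide-modified conditions used for simple oxanorbornenes ([Rh(cod)Cl]2, the same ligand, Bu4NI, PhCO2H, Et3N, tetrahydropyran, 80 to 100 °C). There the inductive pull of C1–Br adds to the bias against C2–O cleavage. This should give 1alpha-bromo-1beta-(benzoyloxymethyl)-3alpha-benzoyloxycyclohex-4-en-2beta-ol F2. DBU in CH2Cl2 then removes the allylic beta hydrogen at C6, antiperiplanar to the alpha C1–Br bond (E2), and gives the conjugated diene 10.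

*Step 7.* Singlet oxygen may add with poor facial selectivity; attack on the alpha face would invert both C1 and C4. An ene reaction at the C7 or C2 hydrogens may compete. The endoperoxide may suffer base-induced Kornblum-DeLaMare cleavage.

The fallback sets out from 10 and comes back at 12. It sets the two C–O bonds one at a time under substrate control. Hydroxyl-directed epoxidation (VO(acac)2 cat., t-BuOOH, CH2Cl2, 0 °C) acts on the only double bond allylic to C2–OH. It gives, syn to that hydroxyl, 1alpha-(benzoyloxymethyl)-3alpha-benzoyloxy-1beta,6beta-epoxycyclohex-4-en-2beta-ol F3. Zerovalent palladium (Pd(PPh3)4 cat., levulinic acid, THF, 0 °C) ionises the allylic C6–O bond with inversion, and the carboxylate attacks C4 anti to the metal. This is the known cis-1,4 addition of carboxylic acids to cyclic diene monoepoxides (Tsuji-Trost type) and gives the 4-O-levulinate of the target F4. Hydrazine acetate in CH2Cl2–MeOH removes the levulinate without touching the benzoates and gives 12.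

*Step 4.* The amide may open the spiro-epoxide nucleophilically at C7. It may lithiate the oxirane CH2, which starts carbenoid chemistry. The strained trisubstituted double bond may also be slow to form.

The fallback sets out from 5 and comes back at 8. Hydrogen bromide is taken out at the aldehyde stage. DBU (CH2Cl2, −20 to 0 °C) dehydrobrominates the tertiary alpha-bromo aldehyde, which has beta hydrogens only at C6, to (1S,4R)-7-oxabicyclo[2.2.1]hepta-2,5-diene-2-carbaldehyde F5. Luche reduction (NaBH4, CeCl3·7H2O, MeOH, −78 °C) reduces the enal 1,2 to 8.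

**Further compounds**
F1 | step 6 | [(1S,2R,4S)-2-bromo-7-oxabicyclo[2.2.1]hept-5-en-2-yl]methyl benzoate | O=C(OC[C@]1(Br)C[C@H]2C=C[C@@H]1O2)c1ccccc1
F2 | step 6 | 1alpha-bromo-1beta-(benzoyloxymethyl)-3alpha-benzoyloxycyclohex-4-en-2beta-ol | O=C(OC[C@]1(Br)CC=C[C@@H](OC(=O)c2ccccc2)[C@@H]1O)c1ccccc1
F3 | step 7 | 1alpha-(benzoyloxymethyl)-3alpha-benzoyloxy-1beta,6beta-epoxycyclohex-4-en-2beta-ol | O=C(OC[C@@]12O[C@@H]1C=C[C@@H](OC(=O)c3ccccc3)[C@@H]2O)c4ccccc4
F4 | step 7 | 4-O-levulinate of the target | O=C(OC[C@@]1(O)C=C[C@H](OC(=O)CCC(C)=O)[C@@H](OC(=O)c2ccccc2)[C@@H]1O)c1ccccc1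
F5 | step 4 | (1S,4R)-7-oxabicyclo[2.2.1]hepta-2,5-diene-2-carbaldehyde | O=CC1=C[C@H]2C=C[C@@H]1O2
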